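## Retrosynthetic overview
- The target comes from its bis(methyl ether) by a final O-demethylation.
- Key disconnection: the ring A–CH2–CH2–ring B bond is made by ring contraction. A 19-membered aza-macrocycle (ring A–CH2–NH–CH2–ring B) loses its nitrogen as N2 to give the 18-membered ring.
- Only one ring is built: first the 19-membered azacycle, from an open-chain dialdehyde and NH3, then its contraction to the 18-membered carbocycle.
- The dialdehyde comes from two iodoaryl ethers (rings A–O–D and rings B–O–C). They are joined through a C2 unit by a double Sonogashira coupling, and the alkyne is then hydrogenated.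
- Rings A–O–D arise by SNAr of 3-iodophenol on an ortho-lithiated and formylated 4-fluorophenol derivative. Rings B–O–C arise by Ullmann coupling of a catechol monoether with 1,4-diiodobenzene, followed by formylation para to OMe.

Assumption: the SMILES has no stereodescriptor and the molecule has no stereocentre or fixed axis or plane, so it is made as the achiral compound drawn. No step has to set or preserve configuration.

## Route

Step 1
Reactants: 1 4-fluorophenol
Product: 2 4-fluoroanisole
Conditions: MeI, K2CO3, acetone, reflux
Reagents that add atoms: iodomethane, CI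
Why: Williamson ether synthesis on the phenoxide masks the future ring A phenol as a methyl ether that survives organolithium, hot carbonate, hydride and radical steps.

Step 2
Reactants: 2 4-fluoroanisole
Product: 4 2-fluoro-5-methoxybenzaldehyde, via aryllithium 3 (not isolated)
Conditions: n-BuLi, PMDTA, THF, −78 °C; DMF, −78 °C to rt; 1 M HCl
Reagents that add atoms: N,N-dimethylformamide, CN(C)C=O
Why: Directed ortho-lithiation with the n-BuLi/PMDTA complex removes the most acidic C–H, next to fluorine rather than next to OMe, and DMF formylates the aryllithium.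

Step 3
Reactants: 4 2-fluoro-5-methoxybenzaldehyde; 5 3-iodophenol
Product: 6 2-(3-iodophenoxy)-5-methoxybenzaldehyde
Conditions: K2CO3, DMA, 150 °C
Reagents that add atoms: none
Why: SNAr (addition–elimination) works because the ortho-formyl group stabilises the Meisenheimer adduct and fluoride leaves, while the C–I bond is inert in the absence of copper or palladium.

Step 4
Reactants: 7 catechol
Product: 8 guaiacol (2-methoxyphenol)
Conditions: 7 (2 equiv), MeI (1 equiv), K2CO3 (1 equiv), acetone, reflux
Reagents that add atoms: iodomethane, CI
Why: Williamson mono-methylation with catechol in excess limits double alkylation, and water washing (catechol) plus base extraction (veratrole) give clean guaiacol.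

Step 5
Reactants: 8 guaiacol; 9 1,4-diiodobenzene
Product: 10 1-(4-iodophenoxy)-2-methoxybenzene
Conditions: 9 (3 equiv), CuI (10 mol %), picolinic acid (20 mol %), K3PO4, DMSO, 90 °C
Reagents that add atoms: none
Why: Ullmann-type C–O coupling tolerates ortho-substituted phenols, and the threefold excess of the symmetrical diiodide holds the reaction at mono-coupling so one iodide remains for step 7.

Step 6
Reactants: 10 1-(4-iodophenoxy)-2-methoxybenzene
Product: 11 3-(4-iodophenoxy)-4-methoxybenzaldehyde
Conditions: Cl2CHOMe, TiCl4, CH2Cl2, 0 °C; ice/1 M HCl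
Reagents that add atoms: dichloromethyl methyl ether, COC(Cl)Cl; water, O
Why: Rieche formylation (electrophilic aromatic substitution) goes para to OMe because OMe is a stronger donor than OAr, and the iodinated ring C is deactivated.

Step 7
Reactants: 11 3-(4-iodophenoxy)-4-methoxybenzaldehyde; 12 trimethylsilylacetylene; 6 2-(3-iodophenoxy)-5-methoxybenzaldehyde
Product: 15 diarylalkyne dialdehyde, via silylalkyne 13 (not isolated), via terminal alkyne 14 (not isolated)
Conditions: 11, 12 (1.05 equiv), PdCl2(PPh3)2 (5 mol %), CuI (10 mol %), Et3N, PhMe, rt; argon purge; then 6, DBU, H2O, 60 °C, same flask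
Reagents that add atoms: none
Why: A Sonogashira coupling, in situ protodesilylation by DBU/H2O and a second Sonogashira coupling run in one flask because both aryl iodides add readily to zerovalent palladium and the non-enolisable aldehydes are spectators.

Step 8
Reactants: 15 diarylalkyne dialdehyde
Product: 16 open-chain bibenzyl dialdehyde
Conditions: H2 (1 atm), 10% Pd/C, Ph2S (1 mol %), EtOAc, rt
Reagents that add atoms: none
Why: Catalytic hydrogenation over sulfide-poisoned Pd/C saturates the alkyne to CH2–CH2 without reducing aromatic aldehydes, and it replaces the rigid rod between rings C and D with a flexible link that allows ring closure.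

Step 9
Reactants: 16 open-chain bibenzyl dialdehyde
Product: 18 nineteen-membered aza-macrocycle, via macrocyclic aldimine 17 (not isolated)
Conditions: NH3 (2 M in EtOH, 1.1 equiv), Ti(OiPr)4 (2.5 equiv), THF/EtOH, 2 mM, rt; NaBH4, 0 °C to rt; aq. NH3 work-up
Reagents that add atoms: ammonia, N
Why: This is a double reductive amination in which the benzylic nitrogen formed on the first aldehyde is far more nucleophilic than NH3 and at 2 mM closes on the second aldehyde of the same molecule to an unstrained aldimine that NaBH4 reduces; this reagent set is known to turn aromatic aldehydes into dibenzylamines.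

Step 10
Reactants: 18 nineteen-membered aza-macrocycle
Product: 20 dihydroptychantol A dimethyl ether, via isodiazene 19 (not isolated)
Conditions: N-(benzyloxy)-N-(pivaloyloxy)-4-(trifluoromethyl)benzamide (1.5 equiv), THF, 5 mM, 45 °C
Reagents that add atoms: none
Why: Proposed new method: ring-contracting nitrogen deletion of a macrocyclic dibenzylic amine (19 to 18 ring atoms), in which the NH attacks the electrophilic nitrogen of the anomeric amide (pivalate leaves) and the adduct collapses with ester formation to isodiazene 19; 19 loses N2 by stepwise homolysis of its two benzylic C–N bonds (a radical path, not a concerted extrusion), and the two benzyl radicals, held together by the rest of the macrocycle, cannot diffuse apart, so their recombination (about 65 kcal/mol released) pays for the ring strain and forms the ring A–CH2–CH2–ring B bond; dilution suppresses tetrazene formation from two isodiazenes; the closest known reaction type is nitrogen deletion of acyclic dibenzylamines to bibenzyls and contraction of five- to seven-membered 2-aryl azacycles with this reagent (related to the oxidation of 1,1-dibenzylhydrazines), not yet shown on a macrocyclic azacyclophane.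

Step 11
Reactants: 20 dihydroptychantol A dimethyl ether
Product: 21 dihydroptychantol A
Conditions: BBr3 (6 equiv), CH2Cl2, −78 °C to rt; H2O
Reagents that add atoms: none
Why: Lewis-acid ether cleavage by BBr3 proceeds by bromide attack at the methyl carbon, so both aryl methyl ethers fall while the two diaryl ethers, which have no sp3 C–O bond, stay intact.

## Compound list
1 | 4-fluorophenol | Oc1ccc(F)cc1 | starting material
2 | 4-fluoroanisole | COc1ccc(F)cc1 | intermediate
3 | (2-fluoro-5-methoxyphenyl)lithium, formed in the flask | COc1ccc(F)c([Li])c1 | intermediate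
4 | 2-fluoro-5-methoxybenzaldehyde | COc1ccc(F)c(C=O)c1 | intermediate
5 | 3-iodophenol | Oc1cccc(I)c1 | starting material
6 | 2-(3-iodophenoxy)-5-methoxybenzaldehyde (rings A–O–D) | COc1ccc(Oc2cccc(I)c2)c(C=O)c1 | intermediate
7 | catechol | Oc1ccccc1O | starting material
8 | guaiacol (2-methoxyphenol) | COc1ccccc1O | intermediate
9 | 1,4-diiodobenzene | Ic1ccc(I)cc1 | starting material
10 | 1-(4-iodophenoxy)-2-methoxybenzene | COc1ccccc1Oc1ccc(I)cc1 | intermediate
11 | 3-(4-iodophenoxy)-4-methoxybenzaldehyde (rings B–O–C) | COc1ccc(C=O)cc1Oc1ccc(I)cc1 | intermediate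
12 | trimethylsilylacetylene | C#C[Si](C)(C)C | starting material
13 | 4-methoxy-3-{4-[(trimethylsilyl)ethynyl]phenoxy}benzaldehyde, formed in the flask | COc1ccc(C=O)cc1Oc1ccc(cc1)C#C[Si](C)(C)C | intermediate
14 | 3-(4-ethynylphenoxy)-4-methoxybenzaldehyde, formed in the flask | COc1ccc(C=O)cc1Oc1ccc(cc1)C#C | intermediate
15 | 3-{4-[(3-(2-formyl-4-methoxyphenoxy)phenyl)ethynyl]phenoxy}-4-methoxybenzaldehyde | COc1ccc(C=O)cc1Oc1ccc(cc1)C#Cc1cccc(c1)Oc1ccc(OC)cc1C=O | intermediate
16 | 3-{4-[2-(3-(2-formyl-4-methoxyphenoxy)phenyl)ethyl]phenoxy}-4-methoxybenzaldehyde | COc1ccc(C=O)cc1Oc1ccc(cc1)CCc1cccc(c1)Oc1ccc(OC)cc1C=O | intermediate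
17 | nineteen-membered (E)-aldimine, ring A–CH2–N=CH–ring B, formed in the flask | COc1ccc2c(c1)C/N=C/c1ccc(OC)c(c1)Oc1ccc(cc1)CCc1cccc(c1)O2 | intermediate
18 | nineteen-membered aza-macrocycle, ring A–CH2–NH–CH2–ring B, otherwise the skeleton of 20 | COc1ccc2c(c1)CNCc1ccc(OC)c(c1)Oc1ccc(cc1)CCc1cccc(c1)O2 | intermediate
19 | isodiazene (N-nitrene) of 18, formed in the flask | COc1ccc2c(c1)C[N+](=[N-])Cc1ccc(OC)c(c1)Oc1ccc(cc1)CCc1cccc(c1)O2 | intermediate
20 | dihydroptychantol A dimethyl ether (eighteen-membered ring) | COc1ccc2c(c1)CCc1ccc(OC)c(c1)Oc1ccc(cc1)CCc1cccc(c1)O2 | intermediate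
21 | dihydroptychantol A | Oc1ccc2c(c1)CCc1ccc(O)c(c1)Oc1ccc(cc1)CCc1cccc(c1)O2 | target

## Step count and risks
Total steps: 11.
Longest linear sequence: 8 steps (1, 2, 3, 7, 8, 9, 10, 11). The branch through steps 4, 5 and 6 is equally long.

**Step 10 (the new ring contraction).**
- Risk: the tethered radical pair may abstract hydrogen, couple through a ring position, or the isodiazene may dimerise.

**Step 9 (macrocyclic double reductive amination).**
- Risk: formation of the bis(primary amine) or of oligomers.
- Fallback: it sets out from 16 and comes back at 18.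
- NaBH4 in MeOH/THF reduces 16 to the bis(benzylic alcohol) F1.
- PBr3 in CH2Cl2 at 0 °C converts F1 into the bis(benzylic bromide) F2.
- Slow addition of F2 to 2-nitrobenzenesulfonamide and Cs2CO3 in DMF closes the ring by double N-alkylation to the N-nosyl macrocycle F3.
- PhSH/K2CO3 in MeCN removes the nosyl group to give 18.

**Step 7 (three reactions in one flask).**
- Risk: oxidative homocoupling of 14, or scrambling by leftover 12.
- Fallback: it sets out from 11 and comes back at 16.
- Suzuki–Miyaura vinylation of 11 (CH2=CHBF3K, PdCl2(dppf), Cs2CO3, THF/H2O, 70 °C) gives the styrene F4.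
- Heck reaction of F4 with 6 (Pd(OAc)2, P(o-tol)3, Et3N, DMF, 100 °C) gives the (E)-stilbene dialdehyde F5.
- Hydrogenation of F5 under the conditions of step 8 gives 16.

## Further compounds
F1 | step 9 | bis(benzylic alcohol) from 16 | COc1ccc(CO)cc1Oc1ccc(cc1)CCc1cccc(c1)Oc1ccc(OC)cc1CO
F2 | step 9 | bis(benzylic bromide) | COc1ccc(CBr)cc1Oc1ccc(cc1)CCc1cccc(c1)Oc1ccc(OC)cc1CBr
F3 | step 9 | N-(2-nitrobenzenesulfonyl) derivative of 18 | COc1ccc2c(c1)CN(S(=O)(=O)c1ccccc1[N+](=O)[O-])Cc1ccc(OC)c(c1)Oc1ccc(cc1)CCc1cccc(c1)O2
F4 | step 7 | 3-(4-ethenylphenoxy)-4-methoxybenzaldehyde | COc1ccc(C=O)cc1Oc1ccc(C=C)cc1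
F5 | step 7 | (E)-stilbene dialdehyde, ring C–CH=CH–ring D | COc1ccc(C=O)cc1Oc1ccc(cc1)/C=C/c1cccc(c1)Oc1ccc(OC)cc1C=O
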